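The upper 4‑arylflavan is disconnected across O1–C2 and C3–C4 of its ring C. Upper C4 is benzylic to ring A, whose ortho carbon C8a carries O1, so C8a–C4a–C4 is the latent oxadiene O=C8a–C4a=C4 of an o‑quinone methide. A chiral phosphoric acid unmasks it from an o‑hydroxybenzhydrol and steers its [4+2] union with ethyl vinyl ether, which closes ring C, sets C4 and leaves a C2 acetal for ring B. The precursor is the carbinol that joins a 2‑hydroxy‑3,4‑bis(benzyloxy)phenyl ring to C6 of the fully benzylated all‑cis (2R,3R,4R) lower flavan‑3,4‑diol.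

Key step: step 15

Remarks
- Stereochemistry: the lower unit is the all‑cis (2R,3R,4R) flavan‑3,4‑diol and the upper unit is 2,4‑trans (2S,4S) in the free phenol. While the phenols are benzylated (25, 26) the CIP label of upper C4 reads R because the ranking of its two aryl groups changes; the geometry is the same.
- Assumption: which antipode of the phosphoric acid shields the required face of the quinone methide cannot be derived with certainty for this substrate. The (R)‑acid is written; its antipode is the drop‑in replacement.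
- Precursor design: lower O3 and O4 stay as benzyl ethers. A cyclic acetal would ionize alongside the C2 acetal in step 16, and esters would not survive the aryllithium. The lower 7‑benzyloxy group is flanked on both sides and twisted out of conjugation, which should keep the lower C4 benzylic ether from ionizing in the two acidic steps.
- Carbinol 22 is used as its epimer mixture and acetal 25 as its C2 epimers, because both centres are erased later.

Step 1
Reactants: 1 gallacetophenone (2,3,4‑trihydroxyacetophenone)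
Product: 2 1‑[3,4‑bis(benzyloxy)‑2‑hydroxyphenyl]ethanone
Conditions: BnBr (2.1 equiv), K2CO3 (2.2 equiv), DMF, rt
Reagents that add atoms: benzyl bromide, BrCc1ccccc1
Why: Williamson etherification; the 2‑hydroxyl is hydrogen‑bonded to the acetyl carbonyl and is the least nucleophilic, so two equivalents of benzyl bromide should take O3 and O4.

Step 2
Reactants: 2 1‑[3,4‑bis(benzyloxy)‑2‑hydroxyphenyl]ethanone
Product: 3 1‑[3,4‑bis(benzyloxy)‑5‑bromo‑2‑hydroxyphenyl]ethanone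
Conditions: NBS, MeCN, 0 °C → rt
Reagents that add atoms: N‑bromosuccinimide, O=C1CCC(=O)N1Br
Why: Electrophilic aromatic bromination; C5 is para to the free hydroxyl and ortho to the 4‑benzyloxy group, the only activated open position (it becomes lower C6).

Step 3
Reactants: 3 1‑[3,4‑bis(benzyloxy)‑5‑bromo‑2‑hydroxyphenyl]ethanone
Product: 4 1‑[3,4‑bis(benzyloxy)‑5‑bromo‑2‑(methoxymethoxy)phenyl]ethanone
Conditions: NaH, MOMCl, DMF, 0 °C
Reagents that add atoms: chloromethyl methyl ether, COCCl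
Why: Phenoxide alkylation masks the phenol so that the chalcone can neither cyclize nor be deactivated as a phenoxide during the epoxidation.

Step 4
Reactants: 4 1‑[3,4‑bis(benzyloxy)‑5‑bromo‑2‑(methoxymethoxy)phenyl]ethanone; 5 4‑benzyloxybenzaldehyde
Product: 6 (E)‑1‑[3,4‑bis(benzyloxy)‑5‑bromo‑2‑(methoxymethoxy)phenyl]‑3‑[4‑(benzyloxy)phenyl]prop‑2‑en‑1‑one
Conditions: KOH, EtOH–THF, rt
Reagents that add atoms: none
Why: Claisen–Schmidt condensation; dehydration of the aldol should give the conjugated (E)‑enone.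

Step 5
Reactants: 6 (E)‑chalcone
Product: 7 {(2R,3S)‑3‑[4‑(benzyloxy)phenyl]oxiran‑2‑yl}[3,4‑bis(benzyloxy)‑5‑bromo‑2‑(methoxymethoxy)phenyl]methanone
Conditions: poly‑L‑leucine (silica‑supported), urea–H2O2, DBU, THF, rt
Reagents that add atoms: urea–hydrogen peroxide, NC(N)=O.OO
Why: Juliá–Colonna epoxidation; the helical peptide should deliver the hydroperoxide to one enone face, giving the (2R,3S)‑trans‑epoxide, the source of absolute configuration for the lower unit.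

Step 6
Reactants: 7 (2R,3S)‑epoxy ketone
Product: 9 (2R,3R)‑7,8‑bis(benzyloxy)‑2‑[4‑(benzyloxy)phenyl]‑6‑bromo‑3‑hydroxychroman‑4‑one, via hydroxy epoxide 8 (not isolated)
Conditions: conc. HCl, MeOH–THF, 55 °C
Reagents that add atoms: none
Why: Acid removes the MOM acetal and the freed phenol opens the epoxide at the benzylic carbon (6‑endo, inversion) to the 2,3‑trans dihydroflavonol; trans is also the thermodynamic isomer, so C3 relays its configuration to C2 even if the opening has cationic character.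

Step 7
Reactants: 9 (2R,3R)‑dihydroflavonol
Product: 11 (2R,3S,4R)‑7,8‑bis(benzyloxy)‑2‑[4‑(benzyloxy)phenyl]‑6‑bromo‑3‑[(2‑methoxypropan‑2‑yl)oxy]chroman‑4‑ol, via ketal ketone 10 (not isolated)
Conditions: 2‑methoxypropene, PPTS (cat.), CH2Cl2, 0 °C; then Et3N, MeOH, NaBH4, 0 °C
Reagents that add atoms: 2‑methoxypropene, C=C(C)OC
Why: Acid‑catalysed enol ether addition caps O3 as an achiral ketal, then NaBH4 should add hydride axially to C4 so that the new hydroxyl is equatorial, trans to O3 and cis to the C2 aryl group, the usual outcome for trans‑dihydroflavonols.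

Step 8
Reactants: 11 (2R,3S,4R)‑ketal alcohol
Product: 13 (2R,3S,4R)‑4,7,8‑tris(benzyloxy)‑2‑[4‑(benzyloxy)phenyl]‑6‑bromochroman‑3‑ol, via benzyl ether ketal 12 (not isolated)
Conditions: NaH, BnBr, Bu4NI (cat.), DMF, 0 °C → rt; then MeOH, 1 M HCl to pH 2, rt
Reagents that add atoms: benzyl bromide, BrCc1ccccc1
Why: Williamson etherification at O4 (the ketal tolerates NaH, and no acyl or silyl group is present to migrate), then brief aqueous acid should hydrolyse the very labile 2‑methoxypropan‑2‑yl ketal and leave the benzyl ethers alone.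

Step 9
Reactants: 13 (2R,3S,4R)‑3‑alcohol
Product: 14 (2R,4R)‑4,7,8‑tris(benzyloxy)‑2‑[4‑(benzyloxy)phenyl]‑6‑bromochroman‑3‑one
Conditions: Dess–Martin periodinane, NaHCO3, CH2Cl2, 0 °C → rt; used crude
Reagents that add atoms: none
Why: Dess–Martin oxidation under buffered, non‑enolizing conditions should give the 3‑ketone without disturbing the flanking C2 and C4 centres.

Step 10
Reactants: 14 (2R,4R)‑3‑ketone
Product: 15 (2R,3R,4R)‑4,7,8‑tris(benzyloxy)‑2‑[4‑(benzyloxy)phenyl]‑6‑bromochroman‑3‑ol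
Conditions: LiBH(sec‑Bu)3 (L‑Selectride), THF, −78 °C; NH4Cl
Reagents that add atoms: none
Why: Bulky‑hydride reduction, as in the conversion of catechin‑type 3‑ketones into the epi series; the hydride should attack equatorially, anti to the cis‑disposed C2 aryl and C4 benzyloxy groups, giving the axial 3‑hydroxyl cis to both, which is the all‑cis array.

Step 11
Reactants: 15 (2R,3R,4R)‑3‑alcohol
Product: 16 (2R,3R,4R)‑3,4,7,8‑tetrakis(benzyloxy)‑2‑[4‑(benzyloxy)phenyl]‑6‑bromochromane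
Conditions: NaH, BnBr, Bu4NI (cat.), DMF, 0 °C → rt
Reagents that add atoms: benzyl bromide, BrCc1ccccc1
Why: Williamson etherification of the remaining secondary alcohol completes a protecting‑group set that falls in a single hydrogenolysis.

Step 12
Reactants: 17 2,3,4‑trihydroxybenzaldehyde
Product: 18 3,4‑bis(benzyloxy)‑2‑hydroxybenzaldehyde
Conditions: BnBr (2.1 equiv), K2CO3 (2.2 equiv), DMF, rt
Reagents that add atoms: benzyl bromide, BrCc1ccccc1
Why: Williamson etherification; as in step 1 the carbonyl‑chelated 2‑hydroxyl should stay free.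

Step 13
Reactants: 18 3,4‑bis(benzyloxy)‑2‑hydroxybenzaldehyde
Product: 19 3,4‑bis(benzyloxy)‑2‑[(tert‑butyldimethylsilyl)oxy]benzaldehyde
Conditions: TBSCl, imidazole, DMF, rt
Reagents that add atoms: tert‑butyldimethylsilyl chloride, CC(C)(C)[Si](C)(C)Cl
Why: Imidazole‑promoted silylation masks the acidic phenol, which would otherwise quench the aryllithium.

Step 14
Reactants: 16 lower‑unit bromide; 19 silylated aldehyde
Product: 22 [3,4‑bis(benzyloxy)‑2‑hydroxyphenyl]{(2R,3R,4R)‑3,4,7,8‑tetrakis(benzyloxy)‑2‑[4‑(benzyloxy)phenyl]chroman‑6‑yl}methanol (both carbinol epimers), via aryllithium 20 (not isolated), via silyl ether adduct 21 (not isolated)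
Conditions: t‑BuLi (2.05 equiv), THF, −78 °C; 19, −78 → 0 °C; then Bu4NF, 0 °C; NH4Cl
Reagents that add atoms: none
Why: Bromine–lithium exchange and 1,2‑addition to the aldehyde form the diaryl carbinol, and fluoride removes the silyl group from whichever oxygen holds it after possible O‑to‑O migration; the carbinol configuration is irrelevant.

Step 15
Reactants: 22 o‑hydroxybenzhydrol (epimer mixture); 23 ethyl vinyl ether
Product: 25 (2R,4R)‑7,8‑bis(benzyloxy)‑2‑ethoxy‑4‑{(2R,3R,4R)‑3,4,7,8‑tetrakis(benzyloxy)‑2‑[4‑(benzyloxy)phenyl]chroman‑6‑yl}chromane (2,4‑cis acetal drawn; its C2 epimer is equally useful), via o‑quinone methide 24 (not isolated)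
Conditions: (R)‑3,3'‑bis(2,4,6‑triisopropylphenyl)‑1,1'‑binaphthyl‑2,2'‑diyl hydrogen phosphate (10 mol %), 23 (5 equiv), 4 Å MS, toluene, 0 °C
Reagents that add atoms: none
Why: The acid protonates the benzhydrol hydroxyl and water leaves with push from the ortho phenol and the para C7 benzyloxy group, giving (E)‑o‑quinone methide 24, which stays hydrogen‑bonded through its carbonyl oxygen to the chiral phosphate. The closest known reaction type is the chiral phosphoric acid catalysed inverse‑electron‑demand [4+2] cycloaddition of o‑quinone methides, generated in situ from o‑hydroxybenzhydrols, with electron‑rich alkenes. Ring C closes in the cycloaddition itself: the oxadiene O=C8a–C4a=C4 and the vinyl ether combine in a concerted, asynchronous event in which C3–C4 bonding leads and O1–C2 follows. C4 is set by the catalyst, whose 3,3'‑aryl groups block one face of the bound methide while the remote lower‑unit stereocentres exert little bias; C2 follows from endo approach and is erased in step 16. The step needs regioselectivity (CH2 terminus to C4, oxygen‑bearing carbon to O1), which the polarity of both partners secures, and chemoselective ionization of the doubly benzylic carbinol over the lower C4 benzyl ether, which the far greater stabilization of the diarylmethyl cation and the weak acid secure.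

Step 16
Reactants: 25 2‑ethoxy‑4‑arylchroman
Product: 26 (2S,4R)‑7,8‑bis(benzyloxy)‑2‑[4‑(benzyloxy)phenyl]‑4‑{(2R,3R,4R)‑3,4,7,8‑tetrakis(benzyloxy)‑2‑[4‑(benzyloxy)phenyl]chroman‑6‑yl}chromane
Conditions: (4‑benzyloxyphenyl)zinc bromide (from (4‑benzyloxyphenyl)magnesium bromide and ZnBr2, THF), BF3·OEt2, CH2Cl2, −78 → −30 °C; NaHCO3
Reagents that add atoms: (4‑benzyloxyphenyl)zinc bromide, Br[Zn]c1ccc(OCc2ccccc2)cc1
Why: Lewis acid mediated acetal substitution; BF3·OEt2 should ionize only the C2 acetal to the cyclic oxocarbenium ion, and the arylzinc should add pseudoaxially on the face anti to the C4 aryl group, placing ring B 2,4‑trans.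

Step 17
Reactants: 26 octa‑O‑benzyl biflavanoid
Product: 27 (2R,3R,4R)‑6‑[(2S,4S)‑7,8‑dihydroxy‑2‑(4‑hydroxyphenyl)chroman‑4‑yl]‑2‑(4‑hydroxyphenyl)chromane‑3,4,7,8‑tetrol (CNP0209379.1)
Conditions: H2 (1 atm), Pd(OH)2/C, THF–MeOH, rt; filtered under argon
Reagents that add atoms: none
Why: Hydrogenolysis of eight benzyl ethers; under neutral conditions the unhindered O–CH2Ph bonds should cleave well before the hindered ring benzylic C–O bonds (O1–C2 of both units, lower C4–O).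

Compound list
1 | gallacetophenone | CC(=O)c1ccc(O)c(O)c1O | starting material
2 | 1‑[3,4‑bis(benzyloxy)‑2‑hydroxyphenyl]ethanone | CC(=O)c1ccc(OCc9ccccc9)c(OCc9ccccc9)c1O | intermediate
3 | 1‑[3,4‑bis(benzyloxy)‑5‑bromo‑2‑hydroxyphenyl]ethanone | CC(=O)c1cc(Br)c(OCc9ccccc9)c(OCc9ccccc9)c1O | intermediate
4 | 1‑[3,4‑bis(benzyloxy)‑5‑bromo‑2‑(methoxymethoxy)phenyl]ethanone | CC(=O)c1cc(Br)c(OCc9ccccc9)c(OCc9ccccc9)c1OCOC | intermediate
5 | 4‑benzyloxybenzaldehyde | O=Cc1ccc(OCc2ccccc2)cc1 | starting material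
6 | (E)‑1‑[3,4‑bis(benzyloxy)‑5‑bromo‑2‑(methoxymethoxy)phenyl]‑3‑[4‑(benzyloxy)phenyl]prop‑2‑en‑1‑one | COCOc1c(C(=O)/C=C/c2ccc(OCc9ccccc9)cc2)cc(Br)c(OCc9ccccc9)c1OCc9ccccc9 | intermediate
7 | {(2R,3S)‑3‑[4‑(benzyloxy)phenyl]oxiran‑2‑yl}[3,4‑bis(benzyloxy)‑5‑bromo‑2‑(methoxymethoxy)phenyl]methanone | COCOc1c(C(=O)[C@@H]2O[C@H]2c2ccc(OCc9ccccc9)cc2)cc(Br)c(OCc9ccccc9)c1OCc9ccccc9 | intermediate
8 | {(2R,3S)‑3‑[4‑(benzyloxy)phenyl]oxiran‑2‑yl}[3,4‑bis(benzyloxy)‑5‑bromo‑2‑hydroxyphenyl]methanone | Oc1c(C(=O)[C@@H]2O[C@H]2c2ccc(OCc9ccccc9)cc2)cc(Br)c(OCc9ccccc9)c1OCc9ccccc9 | intermediate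
9 | (2R,3R)‑7,8‑bis(benzyloxy)‑2‑[4‑(benzyloxy)phenyl]‑6‑bromo‑3‑hydroxychroman‑4‑one | Brc1cc2c(c(OCc9ccccc9)c1OCc9ccccc9)O[C@H](c3ccc(OCc9ccccc9)cc3)[C@@H](O)C2=O | intermediate
10 | (2R,3R)‑7,8‑bis(benzyloxy)‑2‑[4‑(benzyloxy)phenyl]‑6‑bromo‑3‑[(2‑methoxypropan‑2‑yl)oxy]chroman‑4‑one | Brc1cc2c(c(OCc9ccccc9)c1OCc9ccccc9)O[C@H](c3ccc(OCc9ccccc9)cc3)[C@@H](OC(C)(C)OC)C2=O | intermediate
11 | (2R,3S,4R)‑7,8‑bis(benzyloxy)‑2‑[4‑(benzyloxy)phenyl]‑6‑bromo‑3‑[(2‑methoxypropan‑2‑yl)oxy]chroman‑4‑ol | Brc1cc2c(c(OCc9ccccc9)c1OCc9ccccc9)O[C@H](c3ccc(OCc9ccccc9)cc3)[C@@H](OC(C)(C)OC)[C@@H]2O | intermediate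
12 | (2R,3S,4R)‑4,7,8‑tris(benzyloxy)‑2‑[4‑(benzyloxy)phenyl]‑6‑bromo‑3‑[(2‑methoxypropan‑2‑yl)oxy]chromane | Brc1cc2c(c(OCc9ccccc9)c1OCc9ccccc9)O[C@H](c3ccc(OCc9ccccc9)cc3)[C@@H](OC(C)(C)OC)[C@@H]2OCc9ccccc9 | intermediate
13 | (2R,3S,4R)‑4,7,8‑tris(benzyloxy)‑2‑[4‑(benzyloxy)phenyl]‑6‑bromochroman‑3‑ol (2,3‑trans‑3,4‑trans) | Brc1cc2c(c(OCc9ccccc9)c1OCc9ccccc9)O[C@H](c3ccc(OCc9ccccc9)cc3)[C@@H](O)[C@@H]2OCc9ccccc9 | intermediate
14 | (2R,4R)‑4,7,8‑tris(benzyloxy)‑2‑[4‑(benzyloxy)phenyl]‑6‑bromochroman‑3‑one (2,4‑cis) | Brc1cc2c(c(OCc9ccccc9)c1OCc9ccccc9)O[C@H](c3ccc(OCc9ccccc9)cc3)C(=O)[C@@H]2OCc9ccccc9 | intermediate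
15 | (2R,3R,4R)‑4,7,8‑tris(benzyloxy)‑2‑[4‑(benzyloxy)phenyl]‑6‑bromochroman‑3‑ol (all‑cis) | Brc1cc2c(c(OCc9ccccc9)c1OCc9ccccc9)O[C@H](c3ccc(OCc9ccccc9)cc3)[C@H](O)[C@@H]2OCc9ccccc9 | intermediate
16 | (2R,3R,4R)‑3,4,7,8‑tetrakis(benzyloxy)‑2‑[4‑(benzyloxy)phenyl]‑6‑bromochromane | Brc1cc2c(c(OCc9ccccc9)c1OCc9ccccc9)O[C@H](c3ccc(OCc9ccccc9)cc3)[C@H](OCc9ccccc9)[C@@H]2OCc9ccccc9 | intermediate
17 | 2,3,4‑trihydroxybenzaldehyde | O=Cc1ccc(O)c(O)c1O | starting material
18 | 3,4‑bis(benzyloxy)‑2‑hydroxybenzaldehyde | O=Cc1ccc(OCc9ccccc9)c(OCc9ccccc9)c1O | intermediate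
19 | 3,4‑bis(benzyloxy)‑2‑[(tert‑butyldimethylsilyl)oxy]benzaldehyde | O=Cc1ccc(OCc9ccccc9)c(OCc9ccccc9)c1O[Si](C)(C)C(C)(C)C | intermediate
20 | {(2R,3R,4R)‑3,4,7,8‑tetrakis(benzyloxy)‑2‑[4‑(benzyloxy)phenyl]chroman‑6‑yl}lithium | [Li]c1cc2c(c(OCc9ccccc9)c1OCc9ccccc9)O[C@H](c3ccc(OCc9ccccc9)cc3)[C@H](OCc9ccccc9)[C@@H]2OCc9ccccc9 | intermediate
21 | {3,4‑bis(benzyloxy)‑2‑[(tert‑butyldimethylsilyl)oxy]phenyl}{(2R,3R,4R)‑3,4,7,8‑tetrakis(benzyloxy)‑2‑[4‑(benzyloxy)phenyl]chroman‑6‑yl}methanol (carbinol epimers; silyl drawn on the phenolic oxygen) | OC(c1cc2c(c(OCc9ccccc9)c1OCc9ccccc9)O[C@H](c3ccc(OCc9ccccc9)cc3)[C@H](OCc9ccccc9)[C@@H]2OCc9ccccc9)c1ccc(OCc9ccccc9)c(OCc9ccccc9)c1O[Si](C)(C)C(C)(C)C | intermediate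
22 | [3,4‑bis(benzyloxy)‑2‑hydroxyphenyl]{(2R,3R,4R)‑3,4,7,8‑tetrakis(benzyloxy)‑2‑[4‑(benzyloxy)phenyl]chroman‑6‑yl}methanol (carbinol epimers, centre left open) | OC(c1cc2c(c(OCc9ccccc9)c1OCc9ccccc9)O[C@H](c3ccc(OCc9ccccc9)cc3)[C@H](OCc9ccccc9)[C@@H]2OCc9ccccc9)c1ccc(OCc9ccccc9)c(OCc9ccccc9)c1O | intermediate
23 | ethyl vinyl ether | C=COCC | starting material
24 | (E)‑2,3‑bis(benzyloxy)‑6‑({(2R,3R,4R)‑3,4,7,8‑tetrakis(benzyloxy)‑2‑[4‑(benzyloxy)phenyl]chroman‑6‑yl}methylidene)cyclohexa‑2,4‑dien‑1‑one | O=C1C(OCc9ccccc9)=C(OCc9ccccc9)C=C/C1=C\c1cc2c(c(OCc9ccccc9)c1OCc9ccccc9)O[C@H](c3ccc(OCc9ccccc9)cc3)[C@H](OCc9ccccc9)[C@@H]2OCc9ccccc9 | intermediate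
25 | (2R,4R)‑7,8‑bis(benzyloxy)‑2‑ethoxy‑4‑{(2R,3R,4R)‑3,4,7,8‑tetrakis(benzyloxy)‑2‑[4‑(benzyloxy)phenyl]chroman‑6‑yl}chromane | CCO[C@H]1C[C@@H](c2cc3c(c(OCc9ccccc9)c2OCc9ccccc9)O[C@H](c4ccc(OCc9ccccc9)cc4)[C@H](OCc9ccccc9)[C@@H]3OCc9ccccc9)c2ccc(OCc9ccccc9)c(OCc9ccccc9)c2O1 | intermediate
26 | (2S,4R)‑7,8‑bis(benzyloxy)‑2‑[4‑(benzyloxy)phenyl]‑4‑{(2R,3R,4R)‑3,4,7,8‑tetrakis(benzyloxy)‑2‑[4‑(benzyloxy)phenyl]chroman‑6‑yl}chromane (2,4‑trans) | O(Cc9ccccc9)c1ccc([C@@H]2C[C@@H](c3cc4c(c(OCc9ccccc9)c3OCc9ccccc9)O[C@H](c5ccc(OCc9ccccc9)cc5)[C@H](OCc9ccccc9)[C@@H]4OCc9ccccc9)c3ccc(OCc9ccccc9)c(OCc9ccccc9)c3O2)cc1 | intermediate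
27 | (2R,3R,4R)‑6‑[(2S,4S)‑7,8‑dihydroxy‑2‑(4‑hydroxyphenyl)chroman‑4‑yl]‑2‑(4‑hydroxyphenyl)chromane‑3,4,7,8‑tetrol | Oc1ccc([C@@H]2C[C@@H](c3cc4c(c(O)c3O)O[C@H](c3ccc(O)cc3)[C@H](O)[C@@H]4O)c3ccc(O)c(O)c3O2)cc1 | target

Total step count: 17.
Longest linear sequence: 15 steps (steps 1–11 and 14–17, from gallacetophenone 1).

Steps most likely to fail

Step 15. The phosphate may discriminate the two faces of quinone methide 24 poorly, because a vinyl ether offers it no hydrogen‑bond donor and the chiral lower unit may be mismatched; acid‑induced oligomerization of the vinyl ether may also erode conversion. The fallback hands control to a covalently bound auxiliary under non‑acidic conditions; it sets out from phenol 18 and bromide 16 and comes back at 26. Phenol 18 is acylated (Boc2O, cat. DMAP, CH2Cl2) to 3,4‑bis(benzyloxy)‑2‑[(tert‑butoxycarbonyl)oxy]benzaldehyde F1. Commercial (1S,2R)‑2‑phenylcyclohexanol is transvinylated (ethyl vinyl ether, Hg(OAc)2 cat.) to (1S,2R)‑2‑phenylcyclohexyl vinyl ether F2. Aryllithium 20, made from 16 as in step 14, is added to F1 at −78 °C in the presence of F2 and MgBr2·OEt2. On warming, the carbonate should migrate to the benzylic alkoxide, the magnesium phenoxide should expel tert‑butyl carbonate, and quinone methide 24 should be trapped endo on the face set by the auxiliary, giving the 2‑[(1S,2R)‑2‑phenylcyclohexyl]oxy analogue of 25, F3. Under the conditions of step 16, F3 releases the auxiliary alcohol and gives 26. The antipode of the auxiliary is chosen by the same reasoning as the catalyst antipode.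

Step 16. BF3·OEt2 may also ionize the lower C4 benzyl ether, aryl transfer from zinc may be too slow at the temperature that spares that ether, or anti delivery may be eroded. The fallback replaces Lewis‑acid activation of the acetal by an anomeric sulfone; it sets out from 25 and comes back at 26. Benzenesulfinic acid and CaCl2 in CH2Cl2 should exchange ethoxide for sulfinate and give the 2‑(phenylsulfonyl)chroman F4 as C2 epimers. (4‑Benzyloxyphenyl)zinc bromide with ZnBr2 in THF at room temperature should then displace the sulfonyl group through the same oxocarbenium ion, anti to the C4 aryl group, without BF3, giving 26.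

Step 10. The hydride may act as a base on ketone 14, whose C2–H and C4–H are both benzylic and α to the carbonyl, so enolization would scramble C2 and C4; facial selectivity may also be incomplete. The fallback inverts C3 by substitution instead of oxidation and reduction; it sets out from 9 and comes back at 16. Tf2O and pyridine (CH2Cl2, −20 °C) should convert 9 into the (2R,3R)‑3‑trifluoromethanesulfonate F5. CsOAc with 18‑crown‑6 in toluene should displace the triflate with inversion next to the carbonyl, giving the (2R,3S)‑cis‑3‑acetoxy ketone F6. NaBH4 at −20 °C should add hydride anti to the axial acetoxy group, and K2CO3 in MeOH should then remove the acetate, giving the all‑cis (2R,3R,4R)‑7,8‑bis(benzyloxy)‑2‑[4‑(benzyloxy)phenyl]‑6‑bromochromane‑3,4‑diol F7. Double benzylation (NaH, BnBr, DMF) gives 16.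

Further compounds
F1 | step 15 | 3,4‑bis(benzyloxy)‑2‑[(tert‑butoxycarbonyl)oxy]benzaldehyde | O=Cc1ccc(OCc9ccccc9)c(OCc9ccccc9)c1OC(=O)OC(C)(C)C
F2 | step 15 | (1S,2R)‑2‑phenylcyclohexyl vinyl ether | C=CO[C@H]1CCCC[C@@H]1c1ccccc1
F3 | step 15 | (2R,4R)‑7,8‑bis(benzyloxy)‑2‑{[(1S,2R)‑2‑phenylcyclohexyl]oxy}‑4‑{(2R,3R,4R)‑3,4,7,8‑tetrakis(benzyloxy)‑2‑[4‑(benzyloxy)phenyl]chroman‑6‑yl}chromane | O([C@H]5CCCC[C@@H]5c5ccccc5)[C@H]1C[C@@H](c2cc3c(c(OCc9ccccc9)c2OCc9ccccc9)O[C@H](c4ccc(OCc9ccccc9)cc4)[C@H](OCc9ccccc9)[C@@H]3OCc9ccccc9)c2ccc(OCc9ccccc9)c(OCc9ccccc9)c2O1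
F4 | step 16 | (4R)‑7,8‑bis(benzyloxy)‑2‑(phenylsulfonyl)‑4‑{(2R,3R,4R)‑3,4,7,8‑tetrakis(benzyloxy)‑2‑[4‑(benzyloxy)phenyl]chroman‑6‑yl}chromane (C2 epimers) | O=S(=O)(c1ccccc1)C1C[C@@H](c2cc3c(c(OCc9ccccc9)c2OCc9ccccc9)O[C@H](c4ccc(OCc9ccccc9)cc4)[C@H](OCc9ccccc9)[C@@H]3OCc9ccccc9)c2ccc(OCc9ccccc9)c(OCc9ccccc9)c2O1
F5 | step 10 | (2R,3R)‑7,8‑bis(benzyloxy)‑2‑[4‑(benzyloxy)phenyl]‑6‑bromo‑4‑oxochroman‑3‑yl trifluoromethanesulfonate | Brc1cc2c(c(OCc9ccccc9)c1OCc9ccccc9)O[C@H](c3ccc(OCc9ccccc9)cc3)[C@@H](OS(=O)(=O)C(F)(F)F)C2=O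
F6 | step 10 | (2R,3S)‑7,8‑bis(benzyloxy)‑2‑[4‑(benzyloxy)phenyl]‑6‑bromo‑4‑oxochroman‑3‑yl acetate (2,3‑cis) | Brc1cc2c(c(OCc9ccccc9)c1OCc9ccccc9)O[C@H](c3ccc(OCc9ccccc9)cc3)[C@H](OC(C)=O)C2=O
F7 | step 10 | (2R,3R,4R)‑7,8‑bis(benzyloxy)‑2‑[4‑(benzyloxy)phenyl]‑6‑bromochromane‑3,4‑diol | Brc1cc2c(c(OCc9ccccc9)c1OCc9ccccc9)O[C@H](c3ccc(OCc9ccccc9)cc3)[C@H](O)[C@@H]2O
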